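**Retrosynthetic overview**
1. Target 25 comes from ketone 21 by equatorial addition of a hydroxymethyl unit (C17) at C8; the Z-enoate side chain comes from a B-alkyl Suzuki coupling at C12 after hydroboration of a C9 vinyl group.
2. The C4 gem-dimethyl group, H-5 and the C3 alcohol come from 4-methyl-Δ4-3-ketone 11 by reductive methylation and hydride reduction; 11 comes from the cross-conjugated dienone 10.
3. The strategy rests on ring A: its oxygen at C3 lies para to the methyl-bearing quaternary C10, which is bonded to C9, so ring A is a masked 2,4-dimethylphenol. The C9–C10 bond is cut to phenol 9, which carries an (E)-allylic carbonate on a meta tether.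
4. Phenol 9 comes from phenol 7 and allyl methyl carbonate by cross-metathesis; 7 comes from 2,6-dimethylbenzaldehyde by bromination, two-carbon homologation, asymmetric vinylation (C8), silylation and hydroxylation.
5. Ring order: ring A is present from the start as the benzene ring; ring B is closed in step 8; no other ring is formed.

Key step: step 8

Numbering: labdane numbering is used for the bicyclic compounds (ring A = C1–C5 and C10, ring B = C5–C10, side chain C11–C16 on C9, C17 on C8, C20 the methyl on C10).
Assumption: the (R,R,Ra) enantiomer of the binaphthol-derived bis(1-phenylethyl)phosphoramidite is taken as the one that opens the allyl face leading to 9S; if its sense is the reverse, the (S,S,Sa) ligand is used and nothing else changes.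

**Route**

Step 1
Reactants: 1 2,6-dimethylbenzaldehyde
Product: 2 3-bromo-2,6-dimethylbenzaldehyde
Conditions: NBS, H2SO4/CF3CO2H, rt
Reagents that add atoms: N-bromosuccinimide, O=C1CCC(=O)N1Br
Why: Electrophilic aromatic bromination, in which both methyl groups (ortho/para) and the protonated formyl group (meta) direct to C3.

Step 2
Reactants: 2 3-bromo-2,6-dimethylbenzaldehyde
Product: 3 (2E)-3-(3-bromo-2,6-dimethylphenyl)prop-2-enal
Conditions: Ph3P=CHCHO, toluene, 90 °C
Reagents that add atoms: (triphenylphosphoranylidene)acetaldehyde, O=CC=P(c1ccccc1)(c1ccccc1)c1ccccc1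
Why: Wittig olefination with the stabilized formyl ylide should give the E-enal, and the non-enolizable aldehyde 2 cannot self-condense.

Step 3
Reactants: 3 (2E)-3-(3-bromo-2,6-dimethylphenyl)prop-2-enal
Product: 4 3-(3-bromo-2,6-dimethylphenyl)propanal
Conditions: Hantzsch ester, Bn2NH·CF3CO2H (10 mol%), THF, rt
Reagents that add atoms: none
Why: Iminium-mediated organocatalytic transfer hydrogenation reduces only the conjugated C=C bond and leaves the aldehyde and the aryl bromide untouched.

Step 4
Reactants: 4 3-(3-bromo-2,6-dimethylphenyl)propanal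
Product: 5 (3S)-5-(3-bromo-2,6-dimethylphenyl)pent-1-en-3-ol
Conditions: (CH2=CH)2Zn (from CH2=CHMgBr and ZnCl2, salt-free), (+)-MIB (5 mol%), toluene, −10 °C; aq. NH4Cl
Reagents that add atoms: divinylzinc, C=C[Zn]C=C
Why: Amino-alcohol-catalysed enantioselective addition of an alkenylzinc reagent to an aldehyde, in which the zinc complex of (+)-MIB delivers the vinyl group to the Re face and so sets C8 as S.

Step 5
Reactants: 5 (3S)-5-(3-bromo-2,6-dimethylphenyl)pent-1-en-3-ol
Product: 6 {[(3S)-5-(3-bromo-2,6-dimethylphenyl)pent-1-en-3-yl]oxy}(tert-butyl)dimethylsilane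
Conditions: TBSCl, imidazole, DMF, rt
Reagents that add atoms: tert-butyldimethylsilyl chloride, CC(C)(C)[Si](C)(C)Cl
Why: Standard silylation of a secondary alcohol, giving an ether that should survive hydroxide, metathesis, iridium catalysis and dissolving metal.

Step 6
Reactants: 6 {[(3S)-5-(3-bromo-2,6-dimethylphenyl)pent-1-en-3-yl]oxy}(tert-butyl)dimethylsilane
Product: 7 3-[(3S)-3-(tert-butyldimethylsilyloxy)pent-4-en-1-yl]-2,4-dimethylphenol
Conditions: Pd2(dba)3 (2 mol%), tBuXPhos (8 mol%), KOH, 1,4-dioxane/H2O, 100 °C; then aq. NaH2PO4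
Reagents that add atoms: potassium hydroxide, [K+].[OH-]
Why: Palladium-catalysed C–O cross-coupling of an aryl bromide with hydroxide, which tolerates ortho substitution, while the bromide is meta to the tether so no cyclization onto the alkene is possible.

Step 7
Reactants: 7 3-[(3S)-3-(tert-butyldimethylsilyloxy)pent-4-en-1-yl]-2,4-dimethylphenol; 8 allyl methyl carbonate
Product: 9 3-[(3S,4E)-3-(tert-butyldimethylsilyloxy)-6-(methoxycarbonyloxy)hex-4-en-1-yl]-2,4-dimethylphenol
Conditions: second-generation Hoveyda–Grubbs catalyst (5 mol%), 8 (4 equiv), CH2Cl2, 40 °C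
Reagents that add atoms: none
Why: Olefin cross-metathesis, expected to favour the E-alkene next to the bulky silyloxy centre, brings in the carbonate ready-made so that no acylation has to distinguish an alcohol from the free phenol.

Step 8
Reactants: 9 3-[(3S,4E)-3-(tert-butyldimethylsilyloxy)-6-(methoxycarbonyloxy)hex-4-en-1-yl]-2,4-dimethylphenol
Product: 10 (4aS,5S,6S)-6-(tert-butyldimethylsilyloxy)-1,4a-dimethyl-5-vinyl-5,6,7,8-tetrahydronaphthalen-2(4aH)-one (labdane numbering: 8S,9S,10S; 1,4-dien-3-one)
Conditions: [Ir(cod)Cl]2 (4 mol%), (R,R,Ra)-O,O′-(1,1′-binaphthyl-2,2′-diyl) N,N-bis(1-phenylethyl)phosphoramidite (8 mol%), pre-activation with n-PrNH2 (THF, 50 °C); then 9, Li2CO3, THF (0.02 M), 50 °C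
Reagents that add atoms: none
Why: Proposed new method: the catalyst formed from [Ir(cod)Cl]2 and the phosphoramidite ionizes the carbonate of 9 (loss of CO2 and methoxide, which deprotonates the phenol), and the phenoxide attacks the substituted C9 terminus of the allyliridium intermediate through its methyl-bearing para carbon on the face away from the metal, forming C9–C10. The closest known reactions are the iridium-catalysed intramolecular asymmetric allylic dearomatization of para-tethered phenols to spirocyclohexadienones and the para-selective Friedel–Crafts-type allylation of meta-tethered phenols; here the meta tether is combined with a blocked para carbon, so a ring-fused dienone must result. Ring B closes in a 6-exo mode with respect to the allyl unit (branched regiochemistry), which leaves C11=C12 outside the ring as the vinyl group. C9 is set by the ligand, which fixes the allyl face open to the nucleophile and is paired in the matched sense with the (S)-C8 silyloxy centre; C10 is set by the chair-like closure in which vinyl and silyloxy are both equatorial and the planar ring A forces the C10 methyl axial, cis to the vinyl group. The step needs C- over O-allylation and para over ortho attack: the oxygen cannot reach the allyl unit within the molecule and dilution holds back intermolecular ether formation, while the ortho carbon is wedged between the oxygen-bearing and the tether-bearing carbons and would give the less stable linearly conjugated 2,4-dienone. The C10 methyl blocks rearomatization, so the cross-conjugated dienone 10 should persist.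

Step 9
Reactants: 10 dienone (8S,9S,10S)
Product: 11 (8S,9S,10S)-8-(tert-butyldimethylsilyloxy)-4,10-dimethyl-9-vinyl bicyclic 4-en-3-one
Conditions: [(Ph3P)CuH]6 (0.4 equiv), toluene, H2O (3 equiv), rt
Reagents that add atoms: none
Why: Copper hydride conjugate reduction delivers hydride to the unsubstituted β-carbon C1, leaves the fully substituted C4=C5 bond and the isolated vinyl group alone, and the copper enolate is protonated at C2.

Step 10
Reactants: 11 4-en-3-one (8S,9S,10S)
Product: 13 (5S,8S,9S,10R)-8-(tert-butyldimethylsilyloxy)-4,4,10-trimethyl-9-vinyl trans-decalin-3-one, via lithium enolate 12 (not isolated)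
Conditions: Li, NH3(l)/THF, t-BuOH (1 equiv), −78 °C; then MeI, −78 → −33 °C
Reagents that add atoms: iodomethane, CI
Why: Birch-type reductive alkylation of an enone, in which protonation at C5 anti to the axial C10 methyl gives the trans ring fusion (sets C5) and the regiodefined C3–C4 enolate is methylated at C4, while the isolated vinyl group and the silyl ether are inert to lithium in ammonia.

Step 11
Reactants: 13 trans-decalin-3-one (5S,8S,9S,10R)
Product: 14 (3R,5S,8S,9S,10R)-8-(tert-butyldimethylsilyloxy)-4,4,10-trimethyl-9-vinyl trans-decalin-3-ol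
Conditions: NaBH4, MeOH, 0 °C
Reagents that add atoms: none
Why: Borohydride reduction of a 4,4-dimethyl-3-ketone of a trans-decalin should proceed by axial hydride delivery and give the equatorial alcohol, which sets C3 as R.

Step 12
Reactants: 14 decalin-3-ol (3R,5S,8S,9S,10R)
Product: 15 (3R,5S,8S,9S,10R)-8-(tert-butyldimethylsilyloxy)-3-(4-methoxybenzyloxy)-4,4,10-trimethyl-9-vinyl trans-decalin
Conditions: NaH, PMBCl, Bu4NI (cat.), DMF, 0 → 40 °C
Reagents that add atoms: 4-methoxybenzyl chloride, COc1ccc(CCl)cc1
Why: Williamson etherification at a stage without base-sensitive groups gives a C3 ether that is inert to boranes, Grignard reagents and fluoride and is removable oxidatively at the end.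

Step 13
Reactants: 16 methyl but-2-ynoate
Product: 17 methyl (2Z)-3-iodobut-2-enoate
Conditions: NaI, AcOH, 115 °C
Reagents that add atoms: sodium iodide, [Na+].[I-]
Why: Conjugate addition of iodide to the ynoate followed by protonation is a net anti hydroiodination and should give the Z-β-iodoenoate.

Step 14
Reactants: 15 PMB ether (3R,5S,8S,9S,10R); 17 methyl (2Z)-3-iodobut-2-enoate
Product: 19 methyl (13Z)-8-(tert-butyldimethylsilyloxy)-3-(4-methoxybenzyloxy)-17-norlabd-13-en-15-oate (3R,5S,8S,9S,10R), via B-alkyl-9-BBN adduct 18 (not isolated)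
Conditions: 9-BBN, THF, rt → 50 °C; then 17, Pd(dppf)Cl2 (5 mol%), AsPh3, aq. K3PO4, DMF, rt
Reagents that add atoms: none
Why: Anti-Markovnikov hydroboration puts boron on C12, and the B-alkyl Suzuki–Miyaura coupling (oxidative addition of the vinyl iodide to zerovalent palladium, then transmetalation) proceeds with retention, so the Z geometry of 17 is carried into the C13=C14 bond.

Step 15
Reactants: 19 silyl ether (3R,5S,8S,9S,10R)
Product: 20 methyl (13Z)-8-hydroxy-3-(4-methoxybenzyloxy)-17-norlabd-13-en-15-oate (3R,5S,8S,9S,10R)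
Conditions: HF·pyridine, pyridine/THF, 0 °C → rt
Reagents that add atoms: none
Why: Fluoride-mediated desilylation under buffered conditions leaves the PMB ether, the methyl ester and the Z-enoate unchanged.

Step 16
Reactants: 20 C8 alcohol (3R,5S,8S,9S,10R)
Product: 21 methyl (13Z)-3-(4-methoxybenzyloxy)-8-oxo-17-norlabd-13-en-15-oate (3R,5S,9S,10R)
Conditions: Dess–Martin periodinane, NaHCO3, CH2Cl2, rt
Reagents that add atoms: none
Why: Dess–Martin oxidation under near-neutral conditions gives the C8 ketone, and C9 is not at risk because its side chain already sits in the stable equatorial position.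

Step 17
Reactants: 21 C8 ketone (3R,5S,9S,10R)
Product: 23 methyl (13Z)-8,17-dihydroxy-3-(4-methoxybenzyloxy)labd-13-en-15-oate (3R,5S,8R,9S,10R), via silylmethyl carbinol 22 (not isolated)
Conditions: i-PrO(Me)2SiCH2MgCl, CeCl3, THF, −40 → 0 °C; then KF, KHCO3, 30% H2O2, THF/MeOH, rt
Reagents that add atoms: (isopropoxydimethylsilyl)methylmagnesium chloride, CC(C)O[Si](C)(C)C[Mg]Cl; hydrogen peroxide, OO
Why: Tamao hydroxymethylation (Grignard addition, then Tamao–Fleming oxidation of the C–Si bond): the axial trajectory at C8 is blocked by the syn-axial C10 methyl, so the nucleophile should enter equatorially and give the axial tertiary alcohol (8R), while the hindered conjugated ester reacts much more slowly than the ketone.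

Step 18
Reactants: 23 8,17-diol (3R,5S,8R,9S,10R)
Product: 24 methyl (13Z)-8-hydroxy-3-(4-methoxybenzyloxy)-17-oxolabd-13-en-15-oate (3R,5S,8R,9S,10R)
Conditions: SO3·pyridine, DMSO, i-Pr2NEt, CH2Cl2, 0 °C
Reagents that add atoms: none
Why: Parikh–Doering oxidation converts the primary alcohol into the aldehyde without glycol cleavage, and the tertiary C8 alcohol cannot be oxidized.

Step 19
Reactants: 24 PMB-protected hydroxy aldehyde (3R,5S,8R,9S,10R)
Product: 25 methyl (13Z)-3,8-dihydroxy-17-oxolabd-13-en-15-oate (3R,5S,8R,9S,10R), CNP0135080.1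
Conditions: DDQ, CH2Cl2/pH 7 buffer, 0 °C → rt
Reagents that add atoms: none
Why: Oxidative cleavage of the 4-methoxybenzyl ether by DDQ under neutral conditions spares the enoate and the base-sensitive tertiary α-hydroxy aldehyde.

**Compound list**
1 | 2,6-dimethylbenzaldehyde | Cc1cccc(C)c1C=O | starting material
2 | 3-bromo-2,6-dimethylbenzaldehyde | Cc1ccc(Br)c(C)c1C=O | intermediate
3 | (2E)-3-(3-bromo-2,6-dimethylphenyl)prop-2-enal | Cc1ccc(Br)c(C)c1/C=C/C=O | intermediate
4 | 3-(3-bromo-2,6-dimethylphenyl)propanal | Cc1ccc(Br)c(C)c1CCC=O | intermediate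
5 | (3S)-5-(3-bromo-2,6-dimethylphenyl)pent-1-en-3-ol | Cc1ccc(Br)c(C)c1CC[C@H](O)C=C | intermediate
6 | {[(3S)-5-(3-bromo-2,6-dimethylphenyl)pent-1-en-3-yl]oxy}(tert-butyl)dimethylsilane | Cc1ccc(Br)c(C)c1CC[C@H](O[Si](C)(C)C(C)(C)C)C=C | intermediate
7 | 3-[(3S)-3-(tert-butyldimethylsilyloxy)pent-4-en-1-yl]-2,4-dimethylphenol | Cc1ccc(O)c(C)c1CC[C@H](O[Si](C)(C)C(C)(C)C)C=C | intermediate
8 | allyl methyl carbonate | C=CCOC(=O)OC | starting material
9 | 3-[(3S,4E)-3-(tert-butyldimethylsilyloxy)-6-(methoxycarbonyloxy)hex-4-en-1-yl]-2,4-dimethylphenol | Cc1ccc(O)c(C)c1CC[C@H](O[Si](C)(C)C(C)(C)C)/C=C/COC(=O)OC | intermediate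
10 | (4aS,5S,6S)-6-(tert-butyldimethylsilyloxy)-1,4a-dimethyl-5-vinyl-5,6,7,8-tetrahydronaphthalen-2(4aH)-one | C=C[C@H]1[C@]2(C)C=CC(=O)C(C)=C2CC[C@@H]1O[Si](C)(C)C(C)(C)C | intermediate
11 | (8S,9S,10S)-8-(tert-butyldimethylsilyloxy)-4,10-dimethyl-9-vinyl bicyclic 4-en-3-one | C=C[C@H]1[C@]2(C)CCC(=O)C(C)=C2CC[C@@H]1O[Si](C)(C)C(C)(C)C | intermediate
12 | lithium C3–C4 enolate of the trans-fused 4-methyl-3-ketone (5S,8S,9S,10R) | C=C[C@H]1[C@]2(C)CCC(O[Li])=C(C)[C@H]2CC[C@@H]1O[Si](C)(C)C(C)(C)C | intermediate
13 | (5S,8S,9S,10R)-8-(tert-butyldimethylsilyloxy)-4,4,10-trimethyl-9-vinyl trans-decalin-3-one | C=C[C@H]1[C@]2(C)CCC(=O)C(C)(C)[C@H]2CC[C@@H]1O[Si](C)(C)C(C)(C)C | intermediate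
14 | (3R,5S,8S,9S,10R)-8-(tert-butyldimethylsilyloxy)-4,4,10-trimethyl-9-vinyl trans-decalin-3-ol | C=C[C@H]1[C@]2(C)CC[C@@H](O)C(C)(C)[C@H]2CC[C@@H]1O[Si](C)(C)C(C)(C)C | intermediate
15 | (3R,5S,8S,9S,10R)-8-(tert-butyldimethylsilyloxy)-3-(4-methoxybenzyloxy)-4,4,10-trimethyl-9-vinyl trans-decalin | C=C[C@H]1[C@]2(C)CC[C@@H](OCc3ccc(OC)cc3)C(C)(C)[C@H]2CC[C@@H]1O[Si](C)(C)C(C)(C)C | intermediate
16 | methyl but-2-ynoate | CC#CC(=O)OC | starting material
17 | methyl (2Z)-3-iodobut-2-enoate | COC(=O)/C=C(/C)I | intermediate
18 | B-alkyl-9-BBN adduct of 15 (boron on C12) | B1(C2CCCC1CCC2)CC[C@H]3[C@]4(C)CC[C@@H](OCc5ccc(OC)cc5)C(C)(C)[C@H]4CC[C@@H]3O[Si](C)(C)C(C)(C)C | intermediate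
19 | methyl (13Z)-8-(tert-butyldimethylsilyloxy)-3-(4-methoxybenzyloxy)-17-norlabd-13-en-15-oate (3R,5S,8S,9S,10R) | COC(=O)/C=C(/C)CC[C@H]1[C@]2(C)CC[C@@H](OCc3ccc(OC)cc3)C(C)(C)[C@H]2CC[C@@H]1O[Si](C)(C)C(C)(C)C | intermediate
20 | methyl (13Z)-8-hydroxy-3-(4-methoxybenzyloxy)-17-norlabd-13-en-15-oate (3R,5S,8S,9S,10R) | COC(=O)/C=C(/C)CC[C@H]1[C@]2(C)CC[C@@H](OCc3ccc(OC)cc3)C(C)(C)[C@H]2CC[C@@H]1O | intermediate
21 | methyl (13Z)-3-(4-methoxybenzyloxy)-8-oxo-17-norlabd-13-en-15-oate (3R,5S,9S,10R) | COC(=O)/C=C(/C)CC[C@H]1[C@]2(C)CC[C@@H](OCc3ccc(OC)cc3)C(C)(C)[C@H]2CCC1=O | intermediate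
22 | methyl (13Z)-8-hydroxy-17-(isopropoxydimethylsilyl)-3-(4-methoxybenzyloxy)labd-13-en-15-oate (3R,5S,8R,9S,10R) | COC(=O)/C=C(/C)CC[C@H]1[C@]2(C)CC[C@@H](OCc3ccc(OC)cc3)C(C)(C)[C@H]2CC[C@]1(O)C[Si](C)(C)OC(C)C | intermediate
23 | methyl (13Z)-8,17-dihydroxy-3-(4-methoxybenzyloxy)labd-13-en-15-oate (3R,5S,8R,9S,10R) | COC(=O)/C=C(/C)CC[C@H]1[C@]2(C)CC[C@@H](OCc3ccc(OC)cc3)C(C)(C)[C@H]2CC[C@]1(O)CO | intermediate
24 | methyl (13Z)-8-hydroxy-3-(4-methoxybenzyloxy)-17-oxolabd-13-en-15-oate (3R,5S,8R,9S,10R) | COC(=O)/C=C(/C)CC[C@H]1[C@]2(C)CC[C@@H](OCc3ccc(OC)cc3)C(C)(C)[C@H]2CC[C@]1(O)C=O | intermediate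
25 | methyl (13Z)-3,8-dihydroxy-17-oxolabd-13-en-15-oate (3R,5S,8R,9S,10R), CNP0135080.1 | COC(=O)/C=C(/C)CC[C@H]1[C@]2(C)CC[C@@H](O)C(C)(C)[C@H]2CC[C@]1(O)C=O | target

**Step count**
Total step count: 19.
Longest linear sequence: 18 steps (steps 1–12 and 14–19, from 1 to 25); step 13 is the only side-branch step.

**Three steps most likely to fail**

Step 8. The phenoxide may attack through its ortho carbon, or through oxygen on a second molecule. The ligand may also be mismatched with the C8 centre, which would erode the C9/C10 selectivity. The fallback uses the long-known base-mediated intramolecular C-alkylation of phenoxides (Winstein–Masamune type), with no metal and with C8 as the only control element. It sets out from phenol 7. Cross-metathesis with allyl chloride (second-generation Hoveyda–Grubbs catalyst, CH2Cl2, 40 °C) should give the allylic chloride 3-[(3S,4E)-3-(tert-butyldimethylsilyloxy)-6-chlorohex-4-en-1-yl]-2,4-dimethylphenol F1. One equivalent of KOt-Bu in t-BuOH at high dilution then forms the phenoxide, whose para carbon displaces chloride in the SN2′ sense through the same chair (vinyl and silyloxy equatorial, C10 methyl axial). The fallback comes back to the route at dienone 10.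

Step 17. The hindered C8 ketone may enolize instead of adding the bulky silylmethyl Grignard reagent, the reagent may attack the ester, or addition may occur from the axial face. The fallback changes the C17 source to a two-carbon nucleophile that is later cut back, and sets out from ketone 21. Vinylmagnesium bromide with CeCl3 (THF, −78 °C), a small and weakly basic organocerium reagent, should add equatorially to give the tertiary allylic alcohol methyl (13Z)-8-hydroxy-3-(4-methoxybenzyloxy)-8-vinyl-17-norlabd-13-en-15-oate F2. Ozonolysis dosed to a Sudan Red 7B end point (O3, CH2Cl2/pyridine, −78 °C) then cleaves the isolated vinyl group before the ester-deactivated C13=C14 bond. The fallback comes back at aldehyde 24, so compound 23 and step 18 are bypassed.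

Step 10. Proton transfer between enolate 12 and the ketone product in ammonia may return unmethylated 4-methyl ketone and lead to methylation at C2, and O-methylation or over-reduction may compete. The fallback separates reduction from alkylation and sets out from enone 11. After the lithium–ammonia reduction the ammonia is evaporated and enolate 12 is trapped with chlorotrimethylsilane/triethylamine in THF as the isolable trimethylsilyl enol ether (5S,8S,9S,10R)-8-(tert-butyldimethylsilyloxy)-4,10-dimethyl-3-(trimethylsilyloxy)-9-vinyl bicyclic 3-ene F3. Methyllithium in THF at 0 °C regenerates 12 free of ammonia and proton donors, and iodomethane then methylates C4. The fallback comes back at ketone 13.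

**Further compounds**
F1 | step 8 | 3-[(3S,4E)-3-(tert-butyldimethylsilyloxy)-6-chlorohex-4-en-1-yl]-2,4-dimethylphenol | Cc1ccc(O)c(C)c1CC[C@H](O[Si](C)(C)C(C)(C)C)/C=C/CCl
F2 | step 17 | methyl (13Z)-8-hydroxy-3-(4-methoxybenzyloxy)-8-vinyl-17-norlabd-13-en-15-oate | COC(=O)/C=C(/C)CC[C@H]1[C@]2(C)CC[C@@H](OCc3ccc(OC)cc3)C(C)(C)[C@H]2CC[C@]1(O)C=C
F3 | step 10 | (5S,8S,9S,10R)-8-(tert-butyldimethylsilyloxy)-4,10-dimethyl-3-(trimethylsilyloxy)-9-vinyl bicyclic 3-ene | C=C[C@H]1[C@]2(C)CCC(O[Si](C)(C)C)=C(C)[C@H]2CC[C@@H]1O[Si](C)(C)C(C)(C)C
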